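**Retrosynthetic overview**

1. The 1-methylimidazole-2,5-dione ring is attached last: the exocyclic C2–NH–C4' amidine bond is cut to a 2-aminoimidazole and silylated 1-methylparabanic acid, and the 2-amino group is traced back through N3, SO2Me and SMe to a C2 thione.
2. The strategy rests on the imidazole ring: C4, its 4-methoxybenzyl group and N3 are the alpha-carbon, side chain and nitrogen of O-methyltyrosine, while N1, its methyl group and C2 are the atoms of methyl isothiocyanate. The ring is cut at N3–C2 and N1–C5 (Marckwald closure).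
3. C5 is the former carboxyl carbon of the amino acid; its 3-oxygenated 4,5-dimethoxybenzyl group arrives as a benzylic Grignard reagent on the Weinreb amide, the phenol being carried as a benzyl ether.
4. Ring order: imidazole first (step 7); the preformed five-membered trione ring is appended in step 12. The benzyl ether falls in the azide hydrogenation.

Key step: step 7

Remark on the chemistry: compounds 1, 5, 10 and 18 are taken as purchasable. The (S) centre of the tyrosine unit is carried to 9 but becomes sp2 C4 in step 7, so its integrity is not monitored.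

**Route**

Step 1
Reactants: 1 3-hydroxy-4,5-dimethoxybenzaldehyde
Product: 2 3-(benzyloxy)-4,5-dimethoxybenzaldehyde
Conditions: BnBr, K2CO3, DMF, 60 °C
Reagents that add atoms: benzyl bromide, BrCc1ccccc1
Why: Williamson ether synthesis; the phenoxide formed by K2CO3 should be alkylated cleanly by the benzylic bromide while the aldehyde is untouched.

Step 2
Reactants: 2 3-(benzyloxy)-4,5-dimethoxybenzaldehyde
Product: 3 [3-(benzyloxy)-4,5-dimethoxyphenyl]methanol
Conditions: NaBH4, MeOH, 0 °C
Reagents that add atoms: none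
Why: Borohydride reduction of an aryl aldehyde to the benzylic alcohol; the aryl ethers are inert to hydride.

Step 3
Reactants: 3 [3-(benzyloxy)-4,5-dimethoxyphenyl]methanol
Product: 4 1-(benzyloxy)-5-(chloromethyl)-2,3-dimethoxybenzene
Conditions: SOCl2, CH2Cl2, 0 °C → rt; used directly
Reagents that add atoms: thionyl chloride, O=S(Cl)Cl
Why: Deoxychlorination through the chlorosulfite, which should collapse readily at this electron-rich benzylic carbon; the chloride is used at once to limit hydrolysis.

Step 4
Reactants: 5 N-Boc-O-methyl-L-tyrosine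
Product: 6 tert-butyl N-[(2S)-1-[methoxy(methyl)amino]-3-(4-methoxyphenyl)-1-oxopropan-2-yl]carbamate
Conditions: MeNHOMe·HCl, EDC·HCl, HOBt, N-methylmorpholine, CH2Cl2, 0 °C → rt
Reagents that add atoms: N,O-dimethylhydroxylamine hydrochloride, CNOC.Cl
Why: Carbodiimide amide coupling through the HOBt ester should give the Weinreb amide without disturbing the carbamate.

Step 5
Reactants: 6 the Weinreb amide; 4 1-(benzyloxy)-5-(chloromethyl)-2,3-dimethoxybenzene
Product: 8 tert-butyl N-[(2S)-4-[3-(benzyloxy)-4,5-dimethoxyphenyl]-1-(4-methoxyphenyl)-3-oxobutan-2-yl]carbamate, via benzylic Grignard reagent 7 (not isolated)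
Conditions: 4 added slowly to Mg turnings, THF, 0 °C (gives 7); 6, i-PrMgCl (1.0 equiv), THF, −15 °C; then 7 (1.5 equiv), −15 °C → rt; aq. NH4Cl
Reagents that add atoms: none
Why: Weinreb ketone synthesis; the carbamate N–H is first removed by i-PrMgCl so that 7 is not wasted, and the five-membered magnesium chelate of the tetrahedral adduct should block over-addition until the quench releases the ketone.

Step 6
Reactants: 8 the Boc-protected aminoketone
Product: 9 (3S)-3-amino-1-[3-(benzyloxy)-4,5-dimethoxyphenyl]-4-(4-methoxyphenyl)butan-2-one hydrochloride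
Conditions: 4 M HCl in dioxane, rt; precipitation with Et2O
Reagents that add atoms: hydrogen chloride, Cl
Why: Acidolysis of the tert-butyl carbamate with loss of isobutene and CO2; isolation as the ammonium salt should prevent self-condensation of the alpha-aminoketone, and the benzyl ether tolerates anhydrous HCl at rt.

Step 7
Reactants: 9 the aminoketone hydrochloride; 10 methyl isothiocyanate
Product: 12 5-[3-(benzyloxy)-4,5-dimethoxybenzyl]-4-(4-methoxybenzyl)-1-methyl-1,3-dihydro-2H-imidazole-2-thione, via thiourea 11 (not isolated)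
Conditions: 10 (1.1 equiv), Et3N (1.1 equiv, added slowly), CH2Cl2, 0 °C → rt; solvent exchanged for AcOH, 90 °C
Reagents that add atoms: none
Why: Triethylamine frees the amine of 9 in the presence of 10, and the primary amine adds to the isothiocyanate carbon to give thiourea 11 (bond N3–C2); in hot acetic acid the N-methyl nitrogen attacks the protonated ketone in a 5-exo-trig closure (bond N1–C5), and the cyclic carbinolamine should lose water and tautomerise to the aromatic imidazole-2-thione. This is the Marckwald synthesis of imidazole-2-thiones from alpha-aminoketones and isothiocyanates. One ring, the imidazole, is closed and no stereocentre is formed; the tyrosine alpha-carbon becomes sp2 C4, so racemisation on the way is of no concern. The selectivity needed is regiochemical, the methyl group on the nitrogen next to C5, and it is fixed by connectivity: the amino acid nitrogen is already bonded to C4 and to the thiocarbonyl carbon, so only the NHMe nitrogen can reach the ketone. Closure through sulfur to a hemithioketal is reversible and is drained by the N-closure and aromatisation, and trapping the amine as it is released should suppress dihydropyrazine formation.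

Step 8
Reactants: 12 the imidazole-2-thione
Product: 13 5-[3-(benzyloxy)-4,5-dimethoxybenzyl]-4-(4-methoxybenzyl)-1-methyl-2-(methylsulfanyl)-1H-imidazole
Conditions: MeI (1.05 equiv), K2CO3, acetone, rt
Reagents that add atoms: iodomethane, CI
Why: S-alkylation of the thioureide anion; the soft sulfur should react in preference to N3, and the near-stoichiometric charge of MeI avoids quaternisation.

Step 9
Reactants: 13 the 2-(methylsulfanyl)imidazole
Product: 15 5-[3-(benzyloxy)-4,5-dimethoxybenzyl]-4-(4-methoxybenzyl)-1-methyl-2-(methylsulfonyl)-1H-imidazole, via sulfoxide 14 (not isolated)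
Conditions: mCPBA (2.2 equiv), CH2Cl2, 0 °C → rt; aq. Na2S2O3/NaHCO3
Reagents that add atoms: 3-chloroperoxybenzoic acid, OOC(=O)c1cccc(Cl)c1
Why: Stepwise peracid oxidation of sulfide to sulfoxide to sulfone; the sulfur is far more nucleophilic than N3 (protonated by the acid formed) or the arenes, so S-oxidation should be chemoselective.

Step 10
Reactants: 15 the 2-(methylsulfonyl)imidazole
Product: 16 2-azido-5-[3-(benzyloxy)-4,5-dimethoxybenzyl]-4-(4-methoxybenzyl)-1-methyl-1H-imidazole
Conditions: NaN3 (3 equiv), DMSO, 90–100 °C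
Reagents that add atoms: sodium azide, [Na+].[N-]=[N+]=[N-]
Why: Nucleophilic aromatic ipso substitution of a 2-sulfonyl group on a 1-methylimidazole; azide adds at C2 with the charge taken up by N3 and the sulfonyl group, and methanesulfinate leaves.

Step 11
Reactants: 16 the 2-azidoimidazole
Product: 17 5-{[2-amino-4-(4-methoxybenzyl)-1-methyl-1H-imidazol-5-yl]methyl}-2,3-dimethoxyphenol
Conditions: H2 (1 atm), Pd/C, MeOH, rt
Reagents that add atoms: none
Why: Catalytic hydrogenation should reduce the azide to the amine with loss of N2 and hydrogenolyse the O-benzyl ether in the same operation; the imidazolyl–CH2–aryl C–C bonds are inert.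

Step 12
Reactants: 17 the 2-aminoimidazole phenol; 18 1-methylparabanic acid
Product: 20 4-{[5-(3-hydroxy-4,5-dimethoxybenzyl)-4-(4-methoxybenzyl)-1-methyl-1H-imidazol-2-yl]amino}-1-methyl-1H-imidazole-2,5-dione, via silyl imidate 19 (not isolated)
Conditions: 18 (1.5 equiv), N,O-bis(trimethylsilyl)acetamide (1.5 equiv), MeCN, rt (gives 19); then 17, toluene, reflux; MeOH quench
Reagents that add atoms: none
Why: Silylation turns the N3–H/C4=O imide unit of 18 into a silyl imidate, and the exocyclic amine of 17 should add at C4 and expel silanol (addition–elimination, as in silyl-mediated amination of cyclic imides), C4 being more electrophilic than the urea carbonyl C2; the methanol quench reverses any transient silylation of the phenol.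

**Compound list**

1 | 3-hydroxy-4,5-dimethoxybenzaldehyde | COc1cc(C=O)cc(O)c1OC | starting material
2 | 3-(benzyloxy)-4,5-dimethoxybenzaldehyde | COc1cc(C=O)cc(OCc2ccccc2)c1OC | intermediate
3 | [3-(benzyloxy)-4,5-dimethoxyphenyl]methanol | COc1cc(CO)cc(OCc2ccccc2)c1OC | intermediate
4 | 1-(benzyloxy)-5-(chloromethyl)-2,3-dimethoxybenzene | COc1cc(CCl)cc(OCc2ccccc2)c1OC | intermediate
5 | N-Boc-O-methyl-L-tyrosine | COc1ccc(C[C@H](NC(=O)OC(C)(C)C)C(=O)O)cc1 | starting material
6 | tert-butyl N-[(2S)-1-[methoxy(methyl)amino]-3-(4-methoxyphenyl)-1-oxopropan-2-yl]carbamate | COc1ccc(C[C@H](NC(=O)OC(C)(C)C)C(=O)N(C)OC)cc1 | intermediate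
7 | [3-(benzyloxy)-4,5-dimethoxybenzyl]magnesium chloride | COc1cc(C[Mg]Cl)cc(OCc2ccccc2)c1OC | intermediate (not isolated)
8 | tert-butyl N-[(2S)-4-[3-(benzyloxy)-4,5-dimethoxyphenyl]-1-(4-methoxyphenyl)-3-oxobutan-2-yl]carbamate | COc1ccc(C[C@H](NC(=O)OC(C)(C)C)C(=O)Cc2cc(OCc3ccccc3)c(OC)c(OC)c2)cc1 | intermediate
9 | (3S)-3-amino-1-[3-(benzyloxy)-4,5-dimethoxyphenyl]-4-(4-methoxyphenyl)butan-2-one hydrochloride | Cl.N[C@@H](Cc1ccc(OC)cc1)C(=O)Cc1cc(OCc2ccccc2)c(OC)c(OC)c1 | intermediate
10 | methyl isothiocyanate | CN=C=S | starting material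
11 | 1-[(2S)-4-[3-(benzyloxy)-4,5-dimethoxyphenyl]-1-(4-methoxyphenyl)-3-oxobutan-2-yl]-3-methylthiourea | CNC(=S)N[C@@H](Cc1ccc(OC)cc1)C(=O)Cc1cc(OCc2ccccc2)c(OC)c(OC)c1 | intermediate (not isolated)
12 | 5-[3-(benzyloxy)-4,5-dimethoxybenzyl]-4-(4-methoxybenzyl)-1-methyl-1,3-dihydro-2H-imidazole-2-thione | COc1ccc(Cc2[nH]c(=S)n(C)c2Cc2cc(OCc3ccccc3)c(OC)c(OC)c2)cc1 | intermediate
13 | 5-[3-(benzyloxy)-4,5-dimethoxybenzyl]-4-(4-methoxybenzyl)-1-methyl-2-(methylsulfanyl)-1H-imidazole | COc1ccc(Cc2nc(SC)n(C)c2Cc2cc(OCc3ccccc3)c(OC)c(OC)c2)cc1 | intermediate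
14 | 5-[3-(benzyloxy)-4,5-dimethoxybenzyl]-4-(4-methoxybenzyl)-1-methyl-2-(methylsulfinyl)-1H-imidazole (racemic at sulfur) | COc1ccc(Cc2nc(S(C)=O)n(C)c2Cc2cc(OCc3ccccc3)c(OC)c(OC)c2)cc1 | intermediate (not isolated)
15 | 5-[3-(benzyloxy)-4,5-dimethoxybenzyl]-4-(4-methoxybenzyl)-1-methyl-2-(methylsulfonyl)-1H-imidazole | COc1ccc(Cc2nc(S(C)(=O)=O)n(C)c2Cc2cc(OCc3ccccc3)c(OC)c(OC)c2)cc1 | intermediate
16 | 2-azido-5-[3-(benzyloxy)-4,5-dimethoxybenzyl]-4-(4-methoxybenzyl)-1-methyl-1H-imidazole | COc1ccc(Cc2nc(N=[N+]=[N-])n(C)c2Cc2cc(OCc3ccccc3)c(OC)c(OC)c2)cc1 | intermediate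
17 | 5-{[2-amino-4-(4-methoxybenzyl)-1-methyl-1H-imidazol-5-yl]methyl}-2,3-dimethoxyphenol | COc1ccc(Cc2nc(N)n(C)c2Cc2cc(O)c(OC)c(OC)c2)cc1 | intermediate
18 | 1-methylparabanic acid (1-methylimidazolidine-2,4,5-trione) | CN1C(=O)NC(=O)C1=O | starting material
19 | 1-methyl-4-(trimethylsilyloxy)-1H-imidazole-2,5-dione | CN1C(=O)N=C(O[Si](C)(C)C)C1=O | intermediate (not isolated)
20 | 4-{[5-(3-hydroxy-4,5-dimethoxybenzyl)-4-(4-methoxybenzyl)-1-methyl-1H-imidazol-2-yl]amino}-1-methyl-1H-imidazole-2,5-dione | COc1ccc(Cc2nc(NC3=NC(=O)N(C)C3=O)n(C)c2Cc2cc(O)c(OC)c(OC)c2)cc1 | target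

**Step count**

Total: 12 steps. Longest linear sequence: 11 steps (steps 1–3 and 5–12, from aldehyde 1); the tyrosine branch adds step 4.

**Steps most likely to fail**

1. Step 10. The ipso substitution may stall because the 4,5-dialkylimidazole is electron-rich, and the temperatures needed to force it may trigger thermal loss of nitrogen from the azide product. The fallback sets out from thione 12 and gives up sulfur as the leaving group. Oxidative desulfurisation of 12 with 30% aqueous H2O2 in AcOH (0 °C → rt) should give 5-[3-(benzyloxy)-4,5-dimethoxybenzyl]-4-(4-methoxybenzyl)-1-methyl-1H-imidazole F1. Deprotonation at C2 with n-BuLi in THF at −78 °C should give the 2-lithioimidazole F2, and tosyl azide should then transfer the azide by fragmentation of the lithium triazenide. The sequence comes back to the route at 16 and replaces steps 8–10.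

2. Step 5. Wurtz homocoupling may consume the electron-rich benzylic chloride during magnesium insertion, and addition of the benzylic Grignard reagent to the magnesiated amide may be incomplete. The fallback sets out from acid 5 and chloride 4 and replaces the Grignard/Weinreb pair by an organozinc/thioester pair. Steglich thioesterification of 5 (EtSH, DCC, catalytic DMAP, CH2Cl2) should give S-ethyl (2S)-2-[(tert-butoxycarbonyl)amino]-3-(4-methoxyphenyl)propanethioate F3. Zinc insertion into 4 (Zn dust, LiCl, THF, rt), which is little prone to homocoupling, should give [3-(benzyloxy)-4,5-dimethoxybenzyl]zinc chloride F4. Fukuyama coupling of F3 with F4 under PdCl2(PPh3)2 catalysis in THF/toluene at rt comes back to the route at 8.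

3. Step 12. The free phenol and the ring nitrogen may be silylated or acylated in competition with the exocyclic amine, and the addition–elimination may stop short under conditions the phenol tolerates. The fallback sets out from azide 16 and keeps the phenol masked through the condensation. Azide reduction that spares the benzyl ether (H2, Pd/CaCO3 poisoned with Pb(OAc)2, EtOH, rt) should give 2-amino-5-[3-(benzyloxy)-4,5-dimethoxybenzyl]-4-(4-methoxybenzyl)-1-methyl-1H-imidazole F5. Condensation of F5 with a larger excess of 19 (from 18 and N,O-bis(trimethylsilyl)acetamide, toluene, reflux) should give the O-benzyl ether of the target, 4-{[5-[3-(benzyloxy)-4,5-dimethoxybenzyl]-4-(4-methoxybenzyl)-1-methyl-1H-imidazol-2-yl]amino}-1-methyl-1H-imidazole-2,5-dione F6. Non-reductive debenzylation with BCl3 and pentamethylbenzene in CH2Cl2 at −78 °C, which leaves the acylamidine C=N bond and the methyl ethers alone, comes back to the route at 20.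

**Further compounds**

F1 | step 10 | 5-[3-(benzyloxy)-4,5-dimethoxybenzyl]-4-(4-methoxybenzyl)-1-methyl-1H-imidazole | COc1ccc(Cc2ncn(C)c2Cc2cc(OCc3ccccc3)c(OC)c(OC)c2)cc1
F2 | step 10 | {5-[3-(benzyloxy)-4,5-dimethoxybenzyl]-4-(4-methoxybenzyl)-1-methyl-1H-imidazol-2-yl}lithium | [Li]c1nc(Cc2ccc(OC)cc2)c(Cc2cc(OCc3ccccc3)c(OC)c(OC)c2)n1C
F3 | step 5 | S-ethyl (2S)-2-[(tert-butoxycarbonyl)amino]-3-(4-methoxyphenyl)propanethioate | COc1ccc(C[C@H](NC(=O)OC(C)(C)C)C(=O)SCC)cc1
F4 | step 5 | [3-(benzyloxy)-4,5-dimethoxybenzyl]zinc chloride | COc1cc(C[Zn]Cl)cc(OCc2ccccc2)c1OC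
F5 | step 12 | 2-amino-5-[3-(benzyloxy)-4,5-dimethoxybenzyl]-4-(4-methoxybenzyl)-1-methyl-1H-imidazole | COc1ccc(Cc2nc(N)n(C)c2Cc2cc(OCc3ccccc3)c(OC)c(OC)c2)cc1
F6 | step 12 | 4-{[5-[3-(benzyloxy)-4,5-dimethoxybenzyl]-4-(4-methoxybenzyl)-1-methyl-1H-imidazol-2-yl]amino}-1-methyl-1H-imidazole-2,5-dione | COc1ccc(Cc2nc(NC3=NC(=O)N(C)C3=O)n(C)c2Cc2cc(OCc3ccccc3)c(OC)c(OC)c2)cc1
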